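Numbering the ring O-1, then C-2 to C-5, the plan opens one benzylic C–O bond and cuts C-2–C-3 and C-4–C-5. It exploits that HOCH2–C-3–C-4–CH2OH is a disguised γ-butyrolactone flanked by aryl carbinol carbons C-2 and C-5. In one flask a lithiated O-benzylsyringyl dithiane adds to the β-carbon of an (S)-5-(silyloxymethyl)butenolide and the enolate captures O-benzylsyringaldehyde. Two C–C bonds form, and C-4 and C-3 are relayed from the butenolide γ-centre, which is excised later. Equilibrating acid closure then gives the all-trans tetrahydrofuran.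

Key step: step 4

Assumption: (S)-5-(hydroxymethyl)furan-2(5H)-one is taken as a purchasable chiral-pool lactone. Where a carbinol carbon (C-2 or C-5) forms without control its epimers are carried together, so the SMILES show C-2 as in the target and leave C-5 open until step 10.

Abbreviations: Ar = 4-benzyloxy-3,5-dimethoxyphenyl; TBDPS = tert-butyldiphenylsilyl; Piv = pivaloyl. The locants C-2 to C-5 are those of the target ring and are used for all intermediates.

Step 1
Reactants: 1 syringaldehyde; 2 benzyl bromide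
Product: 3 4-benzyloxy-3,5-dimethoxybenzaldehyde
Conditions: K2CO3, DMF, 60 °C
Reagents that add atoms: benzyl bromide 2, BrCc1ccccc1
Why: Williamson ether synthesis, in which the acidic syringyl phenol is ionised by K2CO3 and alkylated by the reactive benzylic bromide, with no stereocentre involved.

Step 2
Reactants: 3 4-benzyloxy-3,5-dimethoxybenzaldehyde; 4 propane-1,3-dithiol
Product: 5 2-(4-benzyloxy-3,5-dimethoxyphenyl)-1,3-dithiane
Conditions: BF3·OEt2 (cat.), CH2Cl2, 0 °C to rt
Reagents that add atoms: propane-1,3-dithiol 4, SCCCS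
Why: Lewis-acid-catalysed dithioacetalisation of an aromatic aldehyde is fast and driven by formation of the six-membered ring, and the aryl benzyl ether tolerates catalytic BF3·OEt2 at this temperature.

Step 3
Reactants: 6 (S)-5-(hydroxymethyl)furan-2(5H)-one
Product: 7 (S)-5-(tert-butyldiphenylsilyloxymethyl)furan-2(5H)-one
Conditions: TBDPSCl, imidazole, CH2Cl2, 0 °C to rt
Reagents that add atoms: tert-butyl(chloro)diphenylsilane, CC(C)(C)[Si](Cl)(c1ccccc1)c1ccccc1
Why: Imidazole-promoted O-silylation of a primary alcohol uses a base too weak to remove the γ-proton, so the S centre is kept and the bulky shield needed in step 4 is installed.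

Step 4
Reactants: 5 2-(4-benzyloxy-3,5-dimethoxyphenyl)-1,3-dithiane; 7 (S)-5-(tert-butyldiphenylsilyloxymethyl)furan-2(5H)-one; 3 4-benzyloxy-3,5-dimethoxybenzaldehyde
Product: 10 (3R,4S,5S)-3-[(R)-Ar(hydroxy)methyl]-4-(2-Ar-1,3-dithian-2-yl)-5-(TBDPS-oxymethyl)oxolan-2-one (trans,trans lactone), via 2-lithiodithiane 8 (not isolated), via lithium lactone enolate 9 (not isolated)
Conditions: 5, n-BuLi, THF, −78 to −30 °C; 7, THF, −78 °C; 3, THF, −78 °C; AcOH, −78 °C
Reagents that add atoms: none
Why: n-BuLi removes the dithiane C-2 proton of 5, the soft sulfur- and aryl-stabilised carbanion 8 adds in Michael fashion to the β-carbon of 7 (C-4–C-5 bond), and the lithium enolate 9 is intercepted by 3 in an aldol addition (C-2–C-3 bond), which is the established tandem conjugate addition–aldol of 2-aryl-2-lithiodithianes with butenolides. No ring is closed in this step. C-4 is controlled by the γ-stereocentre of 7, whose silyloxymethyl arm blocks one face so that 8 enters anti to it, and C-3 is controlled by the new bulky dithianyl group, which sends the aldehyde to the opposite enolate face and gives the trans,trans lactone. The carbinol carbon C-2 is governed only loosely by a closed six-membered lithium-chelated transition state, so its epimer may accompany 10 and is carried on, because step 10 levels this centre. The step needs 1,4- rather than 1,2-attack and addition rather than γ-deprotonation, and these are secured by the delocalised aryl dithiane anion, the low temperature and the poor silyloxide leaving group. The cold acidic quench forestalls retro-aldol.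

Step 5
Reactants: 10 trans,trans dithianyl lactone
Product: 11 (3R,4S,5S)-4-(4-benzyloxy-3,5-dimethoxybenzoyl)-3-[(R)-Ar(hydroxy)methyl]-5-(TBDPS-oxymethyl)oxolan-2-one
Conditions: PhI(OCOCF3)2, MeCN/H2O (9:1), 0 °C
Reagents that add atoms: water, O
Why: Oxidative dithioacetal hydrolysis with a trivalent-iodine reagent attacks sulfur far faster than the trialkoxyarenes, water supplies the carbonyl oxygen, and the mildly acidic medium avoids base-induced β-elimination of the lactone oxygen from the new β-acyloxy ketone, whose trans,trans arrangement is in any case the stable one.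

Step 6
Reactants: 11 keto lactone
Product: 12 (1R,2S,3R,4S)-1-Ar-3-[Ar(hydroxy)methyl]-5-(TBDPS-oxy)-2-(hydroxymethyl)pentane-1,4-diol (C-5 carbinol epimers)
Conditions: LiAlH4, THF, 0 °C to rt; then H2O
Reagents that add atoms: none
Why: Exhaustive hydride reduction opens the lactone to the C-3 hydroxymethyl group plus the arm carbinol and converts the aryl ketone into the C-5 carbinol, which forms without useful control as an epimer pair that step 10 levels, while C-3, C-4 and the silyl ether stay untouched.

Step 7
Reactants: 12 silylated tetraol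
Product: 13 (1R,2S,3R,4S)-1-Ar-3-[Ar(hydroxy)methyl]-2-(hydroxymethyl)pentane-1,4,5-triol (C-5 carbinol epimers)
Conditions: Bu4NF, THF, rt
Reagents that add atoms: none
Why: Fluoride-driven desilylation relies on the strong Si–F bond, is placed after the reduction so that no base-sensitive carbonyl group remains, and makes any silyl shift within the arm glycol irrelevant.

Step 8
Reactants: 13 pentaol
Product: 15 (1R,2S,3S)-1,4-bis(Ar)-2,3-bis(hydroxymethyl)butane-1,4-diol (C-5 carbinol epimers), via formyl triol 14 (not isolated)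
Conditions: NaIO4, THF/H2O (3:1), 0 °C; extraction; NaBH4, MeOH, 0 °C
Reagents that add atoms: none
Why: In this Malaprade glycol cleavage followed by borohydride reduction the arm glycol is the only vicinal diol, so periodate removes just its terminal carbon and erases the borrowed stereocentre, the aldehyde rests as a five-membered lactol that guards C-4 against epimerisation and retro-aldol, and NaBH4 turns it into the C-4 hydroxymethyl group.

Step 9
Reactants: 15 tetraol
Product: 16 (1R,2S,3S)-1,4-bis(Ar)-2,3-bis(pivaloyloxymethyl)butane-1,4-diol (C-5 carbinol epimers)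
Conditions: PivCl (2.2 equiv), pyridine, CH2Cl2, 0 °C
Reagents that add atoms: pivaloyl chloride, CC(C)(C)C(=O)Cl
Why: Sterically selective acylation lets the bulky acid chloride esterify the two primary hydroxyls much faster than the two flanked secondary benzylic ones, and these caps are needed because free hydroxymethyl groups would divert step 10 to the furofuran skeleton.

Step 10
Reactants: 16 diol dipivalate
Product: 17 (2R,3S,4S,5R)-2,5-bis(Ar)-3,4-bis(pivaloyloxymethyl)oxolane
Conditions: CF3CO2H (5 vol%), CH2Cl2, 4 Å MS, 0 °C to rt, stopped once the isomers have converged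
Reagents that add atoms: none
Why: In this acid-catalysed SN1 cyclodehydration of a 1,4-diarylbutane-1,4-diol either trialkoxybenzylic alcohol ionises and the other hydroxyl closes the five-membered ether, and because the product re-ionises under the same conditions C-2 and C-5 should settle, whatever carbinol epimers are fed in, at the all-trans (2R,5R) arrangement dictated by the fixed C-3 and C-4.

Step 11
Reactants: 17 tetrahydrofuran dipivalate
Product: 18 (2R,3S,4S,5R)-2,5-bis(Ar)-3,4-bis(hydroxymethyl)oxolane
Conditions: LiAlH4, THF, 0 °C; then H2O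
Reagents that add atoms: none
Why: Reductive ester cleavage removes the hindered pivalates quickly, and neither the benzyl ethers nor the ring ether or its four stereocentres respond to hydride.

Step 12
Reactants: 18 bis(benzyl ether) diol
Product: 19 (2R,3S,4S,5R)-2,5-bis(4-hydroxy-3,5-dimethoxyphenyl)-3,4-bis(hydroxymethyl)oxolane (target)
Conditions: H2 (1 atm), Pd/C, EtOAc/EtOH, rt, stopped at consumption of 18
Reagents that add atoms: none
Why: Catalytic hydrogenolysis cleaves aryl benzyl ethers on Pd/C much faster than the hindered benzylic C–O bonds of the ring, so a neutral solvent and a timely stop should release both phenols with all four stereocentres intact.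

Compound list
1 | syringaldehyde (4-hydroxy-3,5-dimethoxybenzaldehyde) | COc1cc(C=O)cc(OC)c1O | starting material
2 | benzyl bromide | BrCc1ccccc1 | starting material
3 | 4-benzyloxy-3,5-dimethoxybenzaldehyde | COc1cc(C=O)cc(OC)c1OCc1ccccc1 | intermediate
4 | propane-1,3-dithiol | SCCCS | starting material
5 | 2-(4-benzyloxy-3,5-dimethoxyphenyl)-1,3-dithiane | COc1cc(C2SCCCS2)cc(OC)c1OCc1ccccc1 | intermediate
6 | (S)-5-(hydroxymethyl)furan-2(5H)-one | O=C1O[C@H](CO)C=C1 | starting material
7 | (S)-5-(tert-butyldiphenylsilyloxymethyl)furan-2(5H)-one | O=C1O[C@H](CO[Si](c2ccccc2)(c2ccccc2)C(C)(C)C)C=C1 | intermediate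
8 | 2-lithio-2-(4-benzyloxy-3,5-dimethoxyphenyl)-1,3-dithiane | [Li]C1(c2cc(OC)c(OCc3ccccc3)c(OC)c2)SCCCS1 | intermediate
9 | lithium enolate of (4S,5S)-4-(2-Ar-1,3-dithian-2-yl)-5-(TBDPS-oxymethyl)oxolan-2-one | [Li]OC1=C[C@H](C2(c3cc(OC)c(OCc4ccccc4)c(OC)c3)SCCCS2)[C@@H](CO[Si](c2ccccc2)(c2ccccc2)C(C)(C)C)O1 | intermediate
10 | (3R,4S,5S)-3-[(R)-Ar(hydroxy)methyl]-4-(2-Ar-1,3-dithian-2-yl)-5-(TBDPS-oxymethyl)oxolan-2-one | O=C1O[C@H](CO[Si](c2ccccc2)(c2ccccc2)C(C)(C)C)[C@@H](C2(c3cc(OC)c(OCc4ccccc4)c(OC)c3)SCCCS2)[C@@H]1[C@@H](O)c1cc(OC)c(OCc2ccccc2)c(OC)c1 | intermediate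
11 | (3R,4S,5S)-4-(4-benzyloxy-3,5-dimethoxybenzoyl)-3-[(R)-Ar(hydroxy)methyl]-5-(TBDPS-oxymethyl)oxolan-2-one | O=C1O[C@H](CO[Si](c2ccccc2)(c2ccccc2)C(C)(C)C)[C@@H](C(=O)c2cc(OC)c(OCc3ccccc3)c(OC)c2)[C@@H]1[C@@H](O)c1cc(OC)c(OCc2ccccc2)c(OC)c1 | intermediate
12 | (1R,2S,3R,4S)-1-Ar-3-[Ar(hydroxy)methyl]-5-(TBDPS-oxy)-2-(hydroxymethyl)pentane-1,4-diol, epimers at the side-chain (C-5) carbinol | O[C@@H](c1cc(OC)c(OCc2ccccc2)c(OC)c1)[C@H](CO)[C@H](C(O)c1cc(OC)c(OCc2ccccc2)c(OC)c1)[C@H](O)CO[Si](c1ccccc1)(c1ccccc1)C(C)(C)C | intermediate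
13 | (1R,2S,3R,4S)-1-Ar-3-[Ar(hydroxy)methyl]-2-(hydroxymethyl)pentane-1,4,5-triol, epimers at the C-5 carbinol | O[C@@H](c1cc(OC)c(OCc2ccccc2)c(OC)c1)[C@H](CO)[C@H](C(O)c1cc(OC)c(OCc2ccccc2)c(OC)c1)[C@H](O)CO | intermediate
14 | (2R,3S,4R)-4-Ar-2-[Ar(hydroxy)methyl]-4-hydroxy-3-(hydroxymethyl)butanal, drawn open, resting as five-membered lactols | O[C@@H](c1cc(OC)c(OCc2ccccc2)c(OC)c1)[C@H](CO)[C@H](C(O)c1cc(OC)c(OCc2ccccc2)c(OC)c1)C=O | intermediate
15 | (1R,2S,3S)-1,4-bis(Ar)-2,3-bis(hydroxymethyl)butane-1,4-diol, epimers at C-4 of the chain (C-5 of the target) | O[C@@H](c1cc(OC)c(OCc2ccccc2)c(OC)c1)[C@H](CO)[C@H](C(O)c1cc(OC)c(OCc2ccccc2)c(OC)c1)CO | intermediate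
16 | (1R,2S,3S)-1,4-bis(Ar)-2,3-bis(pivaloyloxymethyl)butane-1,4-diol, same epimer pair | O[C@@H](c1cc(OC)c(OCc2ccccc2)c(OC)c1)[C@H](COC(=O)C(C)(C)C)[C@H](C(O)c1cc(OC)c(OCc2ccccc2)c(OC)c1)COC(=O)C(C)(C)C | intermediate
17 | (2R,3S,4S,5R)-2,5-bis(Ar)-3,4-bis(pivaloyloxymethyl)oxolane, all-trans | COc1cc([C@@H]2O[C@@H](c3cc(OC)c(OCc4ccccc4)c(OC)c3)[C@H](COC(=O)C(C)(C)C)[C@H]2COC(=O)C(C)(C)C)cc(OC)c1OCc1ccccc1 | intermediate
18 | (2R,3S,4S,5R)-2,5-bis(Ar)-3,4-bis(hydroxymethyl)oxolane, all-trans | COc1cc([C@@H]2O[C@@H](c3cc(OC)c(OCc4ccccc4)c(OC)c3)[C@H](CO)[C@H]2CO)cc(OC)c1OCc1ccccc1 | intermediate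
19 | (2R,3S,4S,5R)-2,5-bis(4-hydroxy-3,5-dimethoxyphenyl)-3,4-bis(hydroxymethyl)oxolane, all-trans | COc1cc([C@@H]2O[C@@H](c3cc(OC)c(O)c(OC)c3)[C@H](CO)[C@H]2CO)cc(OC)c1O | target

Total step count: 12. Longest linear sequence: 11 steps (1, 2, then 4 to 12). Step 3 is the only side branch.

Steps most likely to fail

Step 4. Three processes threaten this step. Proton transfer from the butenolide γ-position to the carbanion is one, and attack at the lactone carbonyl is another. The third is sluggish, reversible capture of the crowded enolate by the electron-rich aldehyde.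

The fallback sets out from 5 and 7 and runs only the conjugate addition. The enolate is protonated cold, which should give the isolable (4S,5S)-4-(2-Ar-1,3-dithian-2-yl)-5-(TBDPS-oxymethyl)oxolan-2-one F1. After purification this lactone is re-enolised with LiN(i-Pr)2. It is then transmetallated with ZnCl2 to a less basic enolate whose aldolate reverts less readily, and combined with 3. The same anti relay from the β-substituent applies, and the sequence rejoins the route at 10.

Step 10. The benzylic cation may be captured irreversibly by the other activated arene in a Friedel–Crafts closure to an aryltetralin. Pivalate participation with acyl shift, or stalling before the isomers converge, are the other failure modes.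

The fallback sets out from 16 and removes the benzyl groups first (H2, Pd/C, EtOAc). This gives the bis-phenolic diol dipivalate F4. Its free para-hydroxyl groups let the carbinols ionise through p-quinone methide-type cations under a far weaker acid (catalytic pyridinium p-toluenesulfonate, MeCN, rt to 40 °C). Reversible O-closure then proceeds while arene attack should stay slow, giving the all-trans bis-phenolic tetrahydrofuran dipivalate F5. Transesterification with NaOMe in MeOH under argon rejoins the route at 19.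

Step 5. Unmasking may be slow at the crowded quaternary carbon, and the electron-rich arenes may be oxidised. The lactone may also open by β-elimination once the ketone is free.

The fallback sets out from 10 and reverses the order of events. LiAlH4 first reduces the lactone to the dithianyl triol F2. S-alkylative hydrolysis (MeI, CaCO3, MeCN/H2O, 40 °C) then frees the aryl ketone triol F3. That ketone carries only a poor β-hydroxyl leaving group and should rest as a cyclic hemiketal. NaBH4 in MeOH then rejoins the route at 12.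

Further compounds
F1 | step 4 | (4S,5S)-4-(2-Ar-1,3-dithian-2-yl)-5-(TBDPS-oxymethyl)oxolan-2-one | O=C1C[C@H](C2(c3cc(OC)c(OCc4ccccc4)c(OC)c3)SCCCS2)[C@@H](CO[Si](c2ccccc2)(c2ccccc2)C(C)(C)C)O1
F2 | step 5 | (1R,2S,3S,4S)-1-Ar-3-(2-Ar-1,3-dithian-2-yl)-5-(TBDPS-oxy)-2-(hydroxymethyl)pentane-1,4-diol | O[C@@H](c1cc(OC)c(OCc2ccccc2)c(OC)c1)[C@H](CO)[C@H](C1(c2cc(OC)c(OCc3ccccc3)c(OC)c2)SCCCS1)[C@H](O)CO[Si](c1ccccc1)(c1ccccc1)C(C)(C)C
F3 | step 5 | aryl ketone triol, the C-5 ketone analogue of 12, drawn in its open form | O[C@@H](c1cc(OC)c(OCc2ccccc2)c(OC)c1)[C@H](CO)[C@H](C(=O)c1cc(OC)c(OCc2ccccc2)c(OC)c1)[C@H](O)CO[Si](c1ccccc1)(c1ccccc1)C(C)(C)C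
F4 | step 10 | (1R,2S,3S)-1,4-bis(4-hydroxy-3,5-dimethoxyphenyl)-2,3-bis(pivaloyloxymethyl)butane-1,4-diol, epimers at the second carbinol | O[C@@H](c1cc(OC)c(O)c(OC)c1)[C@H](COC(=O)C(C)(C)C)[C@H](C(O)c1cc(OC)c(O)c(OC)c1)COC(=O)C(C)(C)C
F5 | step 10 | (2R,3S,4S,5R)-2,5-bis(4-hydroxy-3,5-dimethoxyphenyl)-3,4-bis(pivaloyloxymethyl)oxolane | COc1cc([C@@H]2O[C@@H](c3cc(OC)c(O)c(OC)c3)[C@H](COC(=O)C(C)(C)C)[C@H]2COC(=O)C(C)(C)C)cc(OC)c1O
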